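## The problem

The target is a C30 triterpenoid made of two bicyclic halves joined only by a CH2–CH2 chain. The left half is a trans-fused oxepan-3-one/cyclohexane (rings A and B). The right half is a cis-fused cyclopentane/cycloheptane (rings D and C) whose seven-membered ring carries a trisubstituted epoxide. There are ten stereocentres, four on the left and six on the right. The two sets are too far apart to control each other, so each half must be made enantioselectively and the halves joined late between two neopentyl-type positions.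

On the left, the O-bearing ring-fusion CH (C-9a) and the neighbouring quaternary C–CH3 (C-5a) can control the other two centres of ring B. The chain-bearing CH and the tertiary carbinol can settle under thermodynamic control in a chair that has an axial angular methyl. On the right, the CH next to the C(CH3)2 group can control the ring fusion and the ring-D carbinol. An oxygen placed on ring C can then pass its configuration to the chain-bearing CH and from there to the epoxide.

The groups at risk are the epoxide (acid), the two tertiary alcohols (dehydration, and retro-aldol while an aldehyde sits β to one of them) and the ring-A ketone. The feature that invites the key step is the C-9a–C-5a bond. It is the most congested bond of rings A and B, and ring A (ether oxygen, C(CH3)2, three further carbons, C-9a and C-5a) can be closed across it by a [3,3] shift of a lactone-tethered enolate.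

## Retrosynthesis

**Union.** Target 40 is traced back through silyl ether 39 and alkene 38 to aldehyde 22 and sulfone 37 (Julia–Kocienski olefination, then hydrogenation). The cut is the central bond of the two-carbon link. The neighbouring bonds (ring B to CH2, CH2 to ring C) would need a nucleophile or electrophile on a ring carbon flanked by fully substituted centres. The cut gives two halves of equal size. The forward reaction must only tolerate a hindered, enolisable aldehyde, a ketone and an epoxide. The epoxide is brought in with 37 because a final epoxidation of the free alkene would have no directing group and would probably favour the wrong face.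

**Epoxide and chain-bearing centre of ring C.** Sulfone 37 comes from epoxy diol 35 (Mitsunobu thioetherification to 36, then oxidation). The epoxide of 35 is cut back to homoallylic alcohol 34, whose CH2OH delivers oxygen to its own face. The CH2OH–ring bond of 34 is cut by a [2,3]-Wittig–Still rearrangement of stannylmethyl ether 33, made from allylic alcohol 32. This replaces a difficult conjugate addition next to C(CH3)2 by a suprafacial transfer from a carbinol, and that carbinol is set by reagent-controlled reduction of enone 31.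

**Ring D and ring C.** Hydroxy enone 31 is cut at the bond between the ring-fusion carbon and the carbinol carbon, a ketyl–enone cyclisation of keto dienone 30. The ring can only close cis, and the carbinol forms in the same step. Dienone 30 comes from ketal 29, which is the one-carbon ring expansion of silyl dienol ether 26 through cyclopropane 27 and chloro ketone 28. Dienol ether 26 comes from dienone 24 by asymmetric conjugate addition with enolate trapping (zinc enolate 25), and 24 from commercial enone 23. The C(CH3)2 group and the methyl-bearing enone are therefore bought, and only one stereocentre needs a chiral catalyst.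

**Ring B.** Aldehyde 22 is the silyl ether of aldol 21. The bond between the chain-bearing CH and the carbinol carbon is cut, an intramolecular aldol of keto aldehyde 20. It is preferred to adding a methyl nucleophile to a ring-B ketone because both carbonyl partners grow directly from the two handles of the key-step product. Compound 20 comes from 19 and 18 (unmasking and oxidation of the primary alcohol). Diketone 18 comes from bis-enone 17 (hydrogenation), 17 from aldehyde 16 (Wittig), and 16 from diol 15, alcohol 14 and acid 13 (reduction, allylic hydroxylation, double oxidation).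

**Key disconnection.** Acid 13 is cut at the bond between the O-bearing CH and the quaternary carbon. It arises from dioxepanone 10 by Ireland–Claisen rearrangement through silyl ketene acetal 11 and silyl ester 12. One carbinol centre and one alkene geometry in 10 are exchanged for the two adjacent centres and the oxepene ring of 13. The forward reaction must pass through a tether-enforced boat.

**Dioxepanone.** Lactone 10 is cut at the ester C–O bond to hydroxy acid 8 (activated as mixed anhydride 9), which comes from ester 7. The carbinol of 7 is set by CBS reduction of enone 6. The ether of 6 is made by O–H insertion into tertiary alcohol 5 while the future carbinol is still a ketone, so no protecting group is needed to tell the two oxygens apart. Aldol 5 comes from methyl ketone 4 and acetone. Ketone 4 comes from Weinreb amides 3 and 2 and lactone 1, whose ring fixes the (Z)-alkene.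

## Roads not taken

**Alternative 1:** The cut is the O–C(CH3)2 bond of ring A together with the ring-B bond from the keto-ester α-carbon to the quaternary carbon. In the forward step a Lewis acid would open the two epoxides of diepoxy β-keto ester A1 in a cascade to give hydroxy keto ester A2.

- Merits: rings A and B and their fusion form in one step. The ring-A oxygen arrives on the correct carbon, the ester is already the first linker carbon, and the ring-B ketone is placed for a later methyl addition. In step count to an A/B building block this road is clearly shorter than the chosen one, which needs an allylic oxidation and a separate ring-B closure.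
- Weak points: the enol may attack through oxygen instead of carbon. The oxepane closure must go endo at the tertiary epoxide carbon against tetrahydropyran formation. The fusion geometry follows from a folded chain that is not held in place. A methyl nucleophile would then meet an acidic β-keto ester.
- Comparison: the chosen plan sets against this a stepwise stereochemical argument. One carbinol and one alkene geometry are passed on through a tethered boat, and every later centre is set in a step of known sense.

**Alternative 2:** The cut is the O–CH bond at the ring fusion. In the forward step tertiary hydroxy diketone A3 would form a seven-membered hemiketal and be reduced through its oxocarbenium ion to oxepane A4.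

- Merits: this C–O closure is far better precedented than the rearrangement chosen here. Axial hydride delivery gives the trans fusion reliably, and the ring-A ketone is present from the start. As a ring-closing step it is the safer of the two.
- Weak points: it forms no C–C bond, so the quaternary centre must come from other chemistry beforehand. A4 carries a silyloxy group on the carbon that must be bonded to the linker and nothing on the carbon that must become the tertiary carbinol. A long redox and C–C sequence at the most hindered position of ring B would have to follow, and the reduction must discriminate two ketones.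
- Comparison: the chosen plan builds the quaternary carbon and its O-bearing neighbour together and leaves CO2H and CH2CH2O arms that map directly onto ring B.

**Alternative 3:** The cuts are the β C–C bond and the α C–O bond of a cyclopentanone. Enone A5 would take up a vinyl group under copper catalysis, and the enolate would be hydroxylated in the same flask to give A6.

- Merits: short, catalytic and enantioselective. The ring-D carbinol and its neighbour are set in one operation with the hydroxyl trans to the carbon branch, as the target requires. For these two centres it is more direct than the chosen ring-D closure, whose chemoselectivity is less certain.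
- Weak points: it addresses only ring D. The ketone of A6 sits on a carbon that is CH2 in the target, and the carbon that must carry the C(CH3)2 branch is an unactivated methylene. Ring C, its chain-bearing centre, the epoxide and the whole left half remain open.
- Comparison: the chosen route sets the C(CH3)2-bearing centre first and lets the ring fusion and the carbinol follow from it in a cyclisation that can only close cis.

Key step: step 9

## Route

Remark: 2,4,4-trimethylcyclohex-2-en-1-one (23) is taken as purchasable, and the Grignard reagent of commercial 2-(2-bromoethyl)-2-methyl-1,3-dioxolane is treated as a stock reagent.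
Remark: stereocentres that are destroyed again (carbinol carbon C-6 of 15, cyclopropane carbons of 27, chloride-bearing carbon of 28) are left undefined in the SMILES.
Remark: the CBS catalysts and the phosphoramidite are named as the enantiomers that the usual models predict for the required sense.

Step 1
Reactants: 1 4-methyl-5,6-dihydro-2H-pyran-2-one
Product: 2 (Z)-5-hydroxy-N-methoxy-N,3-dimethylpent-2-enamide
Conditions: MeNH(OMe)·HCl, AlMe3, CH2Cl2, 0 °C to rt
Reagents that add atoms: N,O-dimethylhydroxylamine hydrochloride, CNOC.Cl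
Why: Weinreb aminolysis of a lactone with the aluminium amide; the ring holds the carbonyl and the CH2CH2O arm cis, so the (Z)-alkene is obtained without an olefination.

Step 2
Reactants: 2 (Z)-5-hydroxy-N-methoxy-N,3-dimethylpent-2-enamide
Product: 3 (Z)-5-[(tert-butyldimethylsilyl)oxy]-N-methoxy-N,3-dimethylpent-2-enamide
Conditions: t-BuMe2SiCl, imidazole, CH2Cl2, 0 °C to rt
Reagents that add atoms: tert-butyldimethylsilyl chloride, CC(C)(C)[Si](C)(C)Cl
Why: Silylation of a primary alcohol under neutral conditions; it stops relactonisation of the hydroxy amide.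

Step 3
Reactants: 3 (Z)-5-[(tert-butyldimethylsilyl)oxy]-N-methoxy-N,3-dimethylpent-2-enamide
Product: 4 (Z)-6-[(tert-butyldimethylsilyl)oxy]-4-methylhex-3-en-2-one
Conditions: MeMgBr, THF, 0 °C
Reagents that add atoms: methylmagnesium bromide, C[Mg]Br
Why: Weinreb ketone synthesis; the chelated tetrahedral intermediate prevents over-addition, and the β,β-disubstituted alkene resists conjugate addition.

Step 4
Reactants: 4 (Z)-6-[(tert-butyldimethylsilyl)oxy]-4-methylhex-3-en-2-one
Product: 5 (Z)-8-[(tert-butyldimethylsilyl)oxy]-2-hydroxy-2,6-dimethyloct-5-en-4-one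
Conditions: LiN(iPr)2, THF, −78 °C; acetone; aq NH4Cl at −78 °C
Reagents that add atoms: acetone, CC(C)=O
Why: Kinetic α′-deprotonation of the methyl ketone and aldol addition to acetone; the cross-conjugated enolate leaves the alkene geometry untouched, and the cold quench avoids retro-aldol.

Step 5
Reactants: 5 (Z)-8-[(tert-butyldimethylsilyl)oxy]-2-hydroxy-2,6-dimethyloct-5-en-4-one
Product: 6 ethyl 2-{[(Z)-8-[(tert-butyldimethylsilyl)oxy]-2,6-dimethyl-4-oxooct-5-en-2-yl]oxy}acetate
Conditions: N2CHCO2Et (slow addition), Rh2(OAc)4 (1 mol %), CH2Cl2, rt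
Reagents that add atoms: ethyl diazoacetate, CCOC(=O)C=[N+]=[N-]
Why: Rhodium carbenoid O–H insertion etherifies the tertiary alcohol under neutral conditions, where base would cause retro-aldol; the electron-poor enone alkene is a poor partner for cyclopropanation.

Step 6
Reactants: 6 ethyl 2-{[(Z)-8-[(tert-butyldimethylsilyl)oxy]-2,6-dimethyl-4-oxooct-5-en-2-yl]oxy}acetate
Product: 7 ethyl 2-{[(4R,5Z)-8-[(tert-butyldimethylsilyl)oxy]-4-hydroxy-2,6-dimethyloct-5-en-2-yl]oxy}acetate
Conditions: (S)-2-methyl-CBS-oxazaborolidine (0.2 equiv), catecholborane, toluene, −78 °C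
Reagents that add atoms: none
Why: Corey–Bakshi–Shibata reduction of an enone; with the alkenyl arm as the large group the (S)-catalyst delivers hydride to give the (R)-carbinol, the only stereocentre the key step needs, and catecholborane spares the ester.

Step 7
Reactants: 7 ethyl 2-{[(4R,5Z)-8-[(tert-butyldimethylsilyl)oxy]-4-hydroxy-2,6-dimethyloct-5-en-2-yl]oxy}acetate
Product: 8 2-{[(4R,5Z)-8-[(tert-butyldimethylsilyl)oxy]-4-hydroxy-2,6-dimethyloct-5-en-2-yl]oxy}acetic acid
Conditions: LiOH, THF/H2O, 0 °C to rt; 1 M HCl to pH 4
Reagents that add atoms: lithium hydroxide, [Li+].[OH-]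
Why: Ester saponification; no carbonyl remains β to the ether, so there is no elimination pathway, and the mild acidification spares the allylic alcohol and the silyl ether.

Step 8
Reactants: 8 2-{[(4R,5Z)-8-[(tert-butyldimethylsilyl)oxy]-4-hydroxy-2,6-dimethyloct-5-en-2-yl]oxy}acetic acid
Product: 10 (7R)-7-[(Z)-4-[(tert-butyldimethylsilyl)oxy]-2-methylbut-1-en-1-yl]-5,5-dimethyl-1,4-dioxepan-2-one, via mixed anhydride 9 (not isolated)
Conditions: 2,4,6-Cl3C6H2COCl, Et3N, THF, rt; then DMAP, toluene, 80 °C, high dilution
Reagents that add atoms: none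
Why: Yamaguchi lactonisation; the gem-dimethyl group and the ring oxygen ease closure of the seven-membered lactone, and the carbinol centre is not touched.

Step 9
Reactants: 10 (7R)-7-[(Z)-4-[(tert-butyldimethylsilyl)oxy]-2-methylbut-1-en-1-yl]-5,5-dimethyl-1,4-dioxepan-2-one
Product: 13 (2S,3S)-3-{2-[(tert-butyldimethylsilyl)oxy]ethyl}-3,7,7-trimethyl-2,3,6,7-tetrahydrooxepine-2-carboxylic acid, via silyl ketene acetal 11 (not isolated), via trimethylsilyl ester 12 (not isolated)
Conditions: KN(SiMe3)2, Me3SiCl, THF, −78 °C; then toluene, 100 °C; 1 M HCl work-up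
Reagents that add atoms: none
Why: Proposed new method: deprotonation of the α-alkoxy lactone and O-silylation give ketene acetal 11, whose C=C lies inside the seven-membered ring so that the ring oxygen and the ester oxygen are held cis; a [3,3] shift then joins C-3 of the lactone to the alkene terminus while the C-7–O bond breaks, and hydrolysis of silyl ester 12 gives acid 13. The closest known reaction type is the Ireland–Claisen rearrangement of 6-alkenyl-1,4-dioxan-2-ones to dihydropyrans, here extended by one ring atom in the tether. The oxepene is closed by the new σ-bond of the sigmatropic shift and not by a nucleophilic cyclisation: the O–C(CH3)2–CH2 tether bridges the two termini that do not bond, which excludes a chair and enforces a boat with the tether in the two pseudo-axial positions beneath it. The O-bearing centre C-2 is controlled by the ring-locked ketene acetal geometry and by the face of the allyl unit that the (R)-carbinol and the tether leave open. The quaternary centre C-3 is controlled by the (Z)-alkene, which places the CH2CH2O chain pseudo-axial and CH3 pseudo-equatorial, so that CO2H ends cis to CH3. Working through this boat gives the (2S,3S) pair, the one needed for trans fusion of rings A and B. The step needs clean O-silylation, a boat that tolerates the chain eclipsing the ring oxygen across the forming bond, and an intact (Z)-alkene; the internal silyl quench at −78 °C and the gem-dimethyl group, which favours the folded tether, are relied on for this.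

Step 10
Reactants: 13 (2S,3S)-3-{2-[(tert-butyldimethylsilyl)oxy]ethyl}-3,7,7-trimethyl-2,3,6,7-tetrahydrooxepine-2-carboxylic acid
Product: 14 [(2S,3S)-3-{2-[(tert-butyldimethylsilyl)oxy]ethyl}-3,7,7-trimethyl-2,3,6,7-tetrahydrooxepin-2-yl]methanol
Conditions: LiAlH4, THF, 0 °C to rt
Reagents that add atoms: none
Why: Hydride reduction of a carboxylic acid to the primary alcohol; the alkene and the silyl ether are inert, and the α-centre has no enolisable carbonyl left.

Step 11
Reactants: 14 [(2S,3S)-3-{2-[(tert-butyldimethylsilyl)oxy]ethyl}-3,7,7-trimethyl-2,3,6,7-tetrahydrooxepin-2-yl]methanol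
Product: 15 (2S,3S)-3-{2-[(tert-butyldimethylsilyl)oxy]ethyl}-2-(hydroxymethyl)-3,7,7-trimethyl-2,3,6,7-tetrahydrooxepin-6-ol (both C-6 epimers)
Conditions: SeO2 (0.5 equiv), t-BuOOH, CH2Cl2, rt
Reagents that add atoms: selenium dioxide, O=[Se]=O; tert-butyl hydroperoxide, CC(C)(C)OO
Why: Selenium dioxide allylic hydroxylation (ene reaction, then [2,3] shift) returns the double bond to its place, so oxygen enters only at the single allylic CH2 next to C(CH3)2; the new centre is oxidised away in step 12.

Step 12
Reactants: 15 (2S,3S)-3-{2-[(tert-butyldimethylsilyl)oxy]ethyl}-2-(hydroxymethyl)-3,7,7-trimethyl-2,3,6,7-tetrahydrooxepin-6-ol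
Product: 16 (2S,3S)-3-{2-[(tert-butyldimethylsilyl)oxy]ethyl}-3,7,7-trimethyl-6-oxo-2,3,6,7-tetrahydrooxepine-2-carbaldehyde
Conditions: Dess–Martin periodinane, NaHCO3, CH2Cl2, rt
Reagents that add atoms: none
Why: Dess–Martin oxidation of both alcohols at once; the α-alkoxy aldehyde is flanked by a quaternary carbon and should not epimerise under buffered conditions.

Step 13
Reactants: 16 (2S,3S)-3-{2-[(tert-butyldimethylsilyl)oxy]ethyl}-3,7,7-trimethyl-6-oxo-2,3,6,7-tetrahydrooxepine-2-carbaldehyde
Product: 17 (6S,7R)-6-{2-[(tert-butyldimethylsilyl)oxy]ethyl}-2,2,6-trimethyl-7-[(E)-3-oxobut-1-en-1-yl]-6,7-dihydrooxepin-3(2H)-one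
Conditions: Ph3P=CHCOCH3, toluene, 60 °C
Reagents that add atoms: 1-(triphenylphosphoranylidene)propan-2-one, CC(=O)C=P(c1ccccc1)(c1ccccc1)c1ccccc1
Why: Wittig olefination with a stabilised ylide, which reacts with the aldehyde only and is not basic enough to epimerise it.

Step 14
Reactants: 17 (6S,7R)-6-{2-[(tert-butyldimethylsilyl)oxy]ethyl}-2,2,6-trimethyl-7-[(E)-3-oxobut-1-en-1-yl]-6,7-dihydrooxepin-3(2H)-one
Product: 18 (6R,7R)-6-{2-[(tert-butyldimethylsilyl)oxy]ethyl}-2,2,6-trimethyl-7-(3-oxobutyl)oxepan-3-one
Conditions: H2 (1 atm), Pd/C, EtOAc, rt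
Reagents that add atoms: none
Why: Catalytic hydrogenation saturates both enone C=C bonds in one operation, giving the ring-A ketone and the 3-oxobutyl chain.

Step 15
Reactants: 18 (6R,7R)-6-{2-[(tert-butyldimethylsilyl)oxy]ethyl}-2,2,6-trimethyl-7-(3-oxobutyl)oxepan-3-one
Product: 19 (6R,7R)-6-(2-hydroxyethyl)-2,2,6-trimethyl-7-(3-oxobutyl)oxepan-3-one
Conditions: Bu4NF, AcOH, THF, 0 °C to rt
Reagents that add atoms: none
Why: Fluoride desilylation, buffered with acetic acid so that the diketone is not exposed to base.

Step 16
Reactants: 19 (6R,7R)-6-(2-hydroxyethyl)-2,2,6-trimethyl-7-(3-oxobutyl)oxepan-3-one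
Product: 20 2-[(2R,3R)-3,7,7-trimethyl-6-oxo-2-(3-oxobutyl)oxepan-3-yl]acetaldehyde
Conditions: Dess–Martin periodinane, NaHCO3, CH2Cl2, rt
Reagents that add atoms: none
Why: Dess–Martin oxidation of the primary alcohol to the aldehyde without enolising the ketones.

Step 17
Reactants: 20 2-[(2R,3R)-3,7,7-trimethyl-6-oxo-2-(3-oxobutyl)oxepan-3-yl]acetaldehyde
Product: 21 (5aR,6R,7S,9aR)-7-hydroxy-2,2,5a,7-tetramethyl-3-oxodecahydro-1-benzoxepine-6-carbaldehyde
Conditions: pyrrolidine (0.2 equiv), PhCO2H (0.2 equiv), CH2Cl2, rt
Reagents that add atoms: none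
Why: Intramolecular enamine aldol (6-enolexo): the amine condenses with the aldehyde much faster than with either ketone, the enamine carbon adds to the methyl ketone, and the α-branched product forms an enamine only with difficulty, so water should not be lost. Under these reversible conditions the chair with equatorial CHO, equatorial CH3 and axial OH (hydrogen-bonded to CHO, and avoiding a CH3/CH3 syn-diaxial contact with the angular methyl) should dominate, which sets C-6 and C-7.

Step 18
Reactants: 21 (5aR,6R,7S,9aR)-7-hydroxy-2,2,5a,7-tetramethyl-3-oxodecahydro-1-benzoxepine-6-carbaldehyde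
Product: 22 (5aR,6R,7S,9aR)-2,2,5a,7-tetramethyl-3-oxo-7-[(trimethylsilyl)oxy]decahydro-1-benzoxepine-6-carbaldehyde
Conditions: 1-(trimethylsilyl)imidazole, CH2Cl2, rt
Reagents that add atoms: 1-(trimethylsilyl)imidazole, C[Si](C)(C)n1ccnc1
Why: Silylation of a hindered tertiary alcohol with a reagent that does not enolise ketones; it blocks retro-aldol during the olefination.

Step 19
Reactants: 23 2,4,4-trimethylcyclohex-2-en-1-one
Product: 24 2,4,4-trimethylcyclohexa-2,5-dien-1-one
Conditions: 2-iodoxybenzoic acid, DMSO/toluene, 75 °C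
Reagents that add atoms: none
Why: IBX dehydrogenation of a ketone; only the C-5/C-6 positions carry hydrogens, and the quaternary C-4 prevents aromatisation.

Step 20
Reactants: 24 2,4,4-trimethylcyclohexa-2,5-dien-1-one
Product: 26 trimethyl({(6R)-3,5,5-trimethyl-6-[2-(2-methyl-1,3-dioxolan-2-yl)ethyl]cyclohexa-1,3-dien-2-yl}oxy)silane, via zinc enolate 25 (not isolated)
Conditions: [2-(2-methyl-1,3-dioxolan-2-yl)ethyl]MgBr (2 equiv), ZnCl2 (1 equiv), THF/dioxane; Cu(OTf)2 (2 mol %), (S,R,R)-BINOL bis(1-phenylethyl)phosphoramidite (4 mol %), toluene, −30 °C; then Me3SiOTf, −30 °C to rt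
Reagents that add atoms: [2-(2-methyl-1,3-dioxolan-2-yl)ethyl]magnesium bromide, CC1(CC[Mg]Br)OCCO1; trimethylsilyl trifluoromethanesulfonate, C[Si](C)(C)OS(=O)(=O)C(F)(F)F
Why: Copper-catalysed asymmetric conjugate addition of a dialkylzinc to a cyclohexadienone; the α-unsubstituted enone reacts, the ligand selects the enone face and sets the CH next to C(CH3)2, and O-silylation of the zinc enolate gives the cross-conjugated dienol ether regiospecifically.

Step 21
Reactants: 26 trimethyl({(6R)-3,5,5-trimethyl-6-[2-(2-methyl-1,3-dioxolan-2-yl)ethyl]cyclohexa-1,3-dien-2-yl}oxy)silane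
Product: 27 trimethyl({(5R)-2,4,4-trimethyl-5-[2-(2-methyl-1,3-dioxolan-2-yl)ethyl]bicyclo[4.1.0]hept-2-en-1-yl}oxy)silane
Conditions: Et2Zn, CH2I2, CH2Cl2, 0 °C
Reagents that add atoms: diiodomethane, ICI
Why: Simmons–Smith (Furukawa) cyclopropanation; the electrophilic zinc carbenoid attacks the silyl enol ether double bond, not the trisubstituted diene partner.

Step 22
Reactants: 27 trimethyl({(5R)-2,4,4-trimethyl-5-[2-(2-methyl-1,3-dioxolan-2-yl)ethyl]bicyclo[4.1.0]hept-2-en-1-yl}oxy)silane
Product: 29 (5R)-2,4,4-trimethyl-5-[2-(2-methyl-1,3-dioxolan-2-yl)ethyl]cyclohepta-2,6-dien-1-one, via chloro ketone 28 (not isolated)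
Conditions: FeCl3, DMF, 0 °C; then NaOAc, MeOH, reflux
Reagents that add atoms: none
Why: Ito–Saegusa ring expansion: FeCl3 cleaves the internal cyclopropane bond of the siloxycyclopropane to a β-chloro ketone, and acetate eliminates HCl to the cyclohepta-2,6-dienone; the saturated ketal chain offers the intermediate radical no alkene to add to.

Step 23
Reactants: 29 (5R)-2,4,4-trimethyl-5-[2-(2-methyl-1,3-dioxolan-2-yl)ethyl]cyclohepta-2,6-dien-1-one
Product: 30 (5R)-2,4,4-trimethyl-5-(3-oxobutyl)cyclohepta-2,6-dien-1-one
Conditions: pyridinium p-toluenesulfonate, acetone/H2O, 50 °C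
Reagents that add atoms: water, O
Why: Acid-catalysed ketal hydrolysis; the dienone has no acid-labile group.

Step 24
Reactants: 30 (5R)-2,4,4-trimethyl-5-(3-oxobutyl)cyclohepta-2,6-dien-1-one
Product: 31 (1R,3aR,8aR)-1-hydroxy-1,4,4,6-tetramethyl-2,3,3a,4,8,8a-hexahydroazulen-7(1H)-one (cis-fused)
Conditions: SmI2 (2.2 equiv), HMPA, THF, −78 °C; aq NH4Cl
Reagents that add atoms: none
Why: Ketyl–olefin radical cyclisation with SmI2: 5-exo addition to the β-carbon of the unsubstituted enone, the only one within reach. The five-membered ring can only be fused cis to ring C, and the samarium-bound oxygen turns away from the developing enolate, which places OH trans to the ring CH2 and cis to the ring-fusion hydrogen.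

Step 25
Reactants: 31 (1R,3aR,8aR)-1-hydroxy-1,4,4,6-tetramethyl-2,3,3a,4,8,8a-hexahydroazulen-7(1H)-one
Product: 32 (1R,3aR,7S,8aR)-1,4,4,6-tetramethyl-1,2,3,3a,4,7,8,8a-octahydroazulene-1,7-diol
Conditions: (R)-2-methyl-CBS-oxazaborolidine (0.2 equiv), BH3·SMe2, THF, −20 °C
Reagents that add atoms: none
Why: Corey–Bakshi–Shibata reduction of an α-methyl cyclic enone; with the alkenyl arm as the large group the (R)-catalyst gives the (S)-carbinol, whose oxygen lies on the face of ring C that carries ring D, and attack from the open convex face should reinforce this.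

Step 26
Reactants: 32 (1R,3aR,7S,8aR)-1,4,4,6-tetramethyl-1,2,3,3a,4,7,8,8a-octahydroazulene-1,7-diol
Product: 33 (1R,3aR,7S,8aR)-1,4,4,6-tetramethyl-7-[(tributylstannyl)methoxy]-1,2,3,3a,4,7,8,8a-octahydroazulen-1-ol
Conditions: KH (1.1 equiv), Bu3SnCH2I, THF, 0 °C to rt
Reagents that add atoms: tributyl(iodomethyl)stannane, CCCC[Sn](CCCC)(CCCC)CI
Why: Williamson etherification; with one equivalent of base the secondary allylic alkoxide, more acidic and far less hindered than the tertiary one, is alkylated.

Step 27
Reactants: 33 (1R,3aR,7S,8aR)-1,4,4,6-tetramethyl-7-[(tributylstannyl)methoxy]-1,2,3,3a,4,7,8,8a-octahydroazulen-1-ol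
Product: 34 (1R,3aR,5S,8aR)-5-(hydroxymethyl)-1,4,4,6-tetramethyl-1,2,3,3a,4,5,8,8a-octahydroazulen-1-ol
Conditions: n-BuLi (2.2 equiv), THF, −78 to −40 °C
Reagents that add atoms: none
Why: [2,3]-Wittig–Still rearrangement: tin–lithium exchange gives the α-alkoxymethyl anion, which shifts suprafacially, so CH2OH is delivered to the ring carbon next to C(CH3)2 on the face that held the oxygen, and the double bond moves to its final trisubstituted position.

Step 28
Reactants: 34 (1R,3aR,5S,8aR)-5-(hydroxymethyl)-1,4,4,6-tetramethyl-1,2,3,3a,4,5,8,8a-octahydroazulen-1-ol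
Product: 35 epoxy diol: the 6,7-epoxide of 34 with the oxygen cis to CH2OH
Conditions: VO(acac)2 (5 mol %), t-BuOOH, CH2Cl2, 0 °C to rt
Reagents that add atoms: tert-butyl hydroperoxide, CC(C)(C)OO
Why: Vanadium-catalysed hydroxyl-directed epoxidation of a homoallylic alcohol; the primary CH2OH binds the metal and delivers oxygen to its own face, which is the face required, while the distant tertiary hydroxyl cannot compete.

Step 29
Reactants: 35 epoxy diol
Product: 36 5-({[epoxy-hydroxy-tetramethyl-decahydroazulenyl]methyl}sulfanyl)-1-phenyl-1H-tetrazole (sulfide of 35)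
Conditions: 1-phenyl-1H-tetrazole-5-thiol, PPh3, iPrO2CN=NCO2iPr, THF, 0 °C to rt
Reagents that add atoms: 1-phenyl-1H-tetrazole-5-thiol, Sc1nnnn1-c1ccccc1
Why: Mitsunobu thioetherification of the primary alcohol; the tertiary alcohol and the epoxide do not react under these neutral conditions.

Step 30
Reactants: 36 sulfide of 35
Product: 37 5-({[epoxy-hydroxy-tetramethyl-decahydroazulenyl]methyl}sulfonyl)-1-phenyl-1H-tetrazole (sulfone)
Conditions: 3-ClC6H4CO3H, NaHCO3, CH2Cl2, 0 °C to rt
Reagents that add atoms: 3-chloroperbenzoic acid, OOC(=O)c1cccc(Cl)c1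
Why: Peracid oxidation of sulfide to sulfone; no alkene is left in the molecule, and the buffer protects the epoxide.

Step 31
Reactants: 37 sulfone; 22 (5aR,6R,7S,9aR)-2,2,5a,7-tetramethyl-3-oxo-7-[(trimethylsilyl)oxy]decahydro-1-benzoxepine-6-carbaldehyde
Product: 38 (E)-alkene joining C-6 of the benzoxepine to the ring-C carbon through CH=CH
Conditions: KN(SiMe3)2 (2.1 equiv), 1,2-dimethoxyethane, −78 °C; then 22, −78 °C to rt
Reagents that add atoms: none
Why: Julia–Kocienski olefination; the sulfonyl carbanion adds to the aldehyde much faster than to the hindered ring-A ketone, and it cannot open the epoxide because it sits on the same face as the epoxide oxygen. The alkene geometry is irrelevant, since the alkene is hydrogenated next.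

Step 32
Reactants: 38 (E)-alkene
Product: 39 7-O-trimethylsilyl ether of the target
Conditions: H2 (1 atm), Pd/C, EtOAc, rt
Reagents that add atoms: none
Why: Catalytic hydrogenation of the only alkene; the trialkyl epoxide is not allylic to it and should survive neutral conditions.

Step 33
Reactants: 39 7-O-trimethylsilyl ether of the target
Product: 40 CNP0259752.1
Conditions: Bu4NF, THF, 0 °C
Reagents that add atoms: none
Why: Fluoride cleavage of the trimethylsilyl ether; the conditions are non-acidic, so the epoxide and the tertiary alcohols are left intact.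

## Compound list

1 | 4-methyl-5,6-dihydro-2H-pyran-2-one | CC1=CC(=O)OCC1 | starting material
2 | (Z)-5-hydroxy-N-methoxy-N,3-dimethylpent-2-enamide | CON(C)C(=O)/C=C(/C)CCO | intermediate
3 | (Z)-5-[(tert-butyldimethylsilyl)oxy]-N-methoxy-N,3-dimethylpent-2-enamide | CON(C)C(=O)/C=C(/C)CCO[Si](C)(C)C(C)(C)C | intermediate
4 | (Z)-6-[(tert-butyldimethylsilyl)oxy]-4-methylhex-3-en-2-one | CC(=O)/C=C(/C)CCO[Si](C)(C)C(C)(C)C | intermediate
5 | (Z)-8-[(tert-butyldimethylsilyl)oxy]-2-hydroxy-2,6-dimethyloct-5-en-4-one | CC(C)(O)CC(=O)/C=C(/C)CCO[Si](C)(C)C(C)(C)C | intermediate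
6 | ethyl 2-{[(Z)-8-[(tert-butyldimethylsilyl)oxy]-2,6-dimethyl-4-oxooct-5-en-2-yl]oxy}acetate | CCOC(=O)COC(C)(C)CC(=O)/C=C(/C)CCO[Si](C)(C)C(C)(C)C | intermediate
7 | ethyl 2-{[(4R,5Z)-8-[(tert-butyldimethylsilyl)oxy]-4-hydroxy-2,6-dimethyloct-5-en-2-yl]oxy}acetate | CCOC(=O)COC(C)(C)C[C@@H](O)/C=C(/C)CCO[Si](C)(C)C(C)(C)C | intermediate
8 | 2-{[(4R,5Z)-8-[(tert-butyldimethylsilyl)oxy]-4-hydroxy-2,6-dimethyloct-5-en-2-yl]oxy}acetic acid | OC(=O)COC(C)(C)C[C@@H](O)/C=C(/C)CCO[Si](C)(C)C(C)(C)C | intermediate
9 | mixed anhydride of 8 and 2,4,6-trichlorobenzoic acid (not isolated) | O=C(OC(=O)COC(C)(C)C[C@@H](O)/C=C(/C)CCO[Si](C)(C)C(C)(C)C)c1c(Cl)cc(Cl)cc1Cl | intermediate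
10 | (7R)-7-[(Z)-4-[(tert-butyldimethylsilyl)oxy]-2-methylbut-1-en-1-yl]-5,5-dimethyl-1,4-dioxepan-2-one | O=C1COC(C)(C)C[C@@H](O1)/C=C(/C)CCO[Si](C)(C)C(C)(C)C | intermediate
11 | trimethylsilyl ketene acetal of 10 (not isolated) | C[Si](C)(C)OC1=COC(C)(C)C[C@@H](O1)/C=C(/C)CCO[Si](C)(C)C(C)(C)C | intermediate
12 | trimethylsilyl ester of 13 (not isolated) | CC1(C)O[C@H](C(=O)O[Si](C)(C)C)[C@@](C)(CCO[Si](C)(C)C(C)(C)C)C=CC1 | intermediate
13 | (2S,3S)-3-{2-[(tert-butyldimethylsilyl)oxy]ethyl}-3,7,7-trimethyl-2,3,6,7-tetrahydrooxepine-2-carboxylic acid | CC1(C)O[C@H](C(=O)O)[C@@](C)(CCO[Si](C)(C)C(C)(C)C)C=CC1 | intermediate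
14 | [(2S,3S)-3-{2-[(tert-butyldimethylsilyl)oxy]ethyl}-3,7,7-trimethyl-2,3,6,7-tetrahydrooxepin-2-yl]methanol | CC1(C)O[C@H](CO)[C@@](C)(CCO[Si](C)(C)C(C)(C)C)C=CC1 | intermediate
15 | (2S,3S)-3-{2-[(tert-butyldimethylsilyl)oxy]ethyl}-2-(hydroxymethyl)-3,7,7-trimethyl-2,3,6,7-tetrahydrooxepin-6-ol, both C-6 epimers | CC1(C)O[C@H](CO)[C@@](C)(CCO[Si](C)(C)C(C)(C)C)C=CC1O | intermediate
16 | (2S,3S)-3-{2-[(tert-butyldimethylsilyl)oxy]ethyl}-3,7,7-trimethyl-6-oxo-2,3,6,7-tetrahydrooxepine-2-carbaldehyde | CC1(C)O[C@H](C=O)[C@@](C)(CCO[Si](C)(C)C(C)(C)C)C=CC1=O | intermediate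
17 | (6S,7R)-6-{2-[(tert-butyldimethylsilyl)oxy]ethyl}-2,2,6-trimethyl-7-[(E)-3-oxobut-1-en-1-yl]-6,7-dihydrooxepin-3(2H)-one | CC1(C)O[C@H](/C=C/C(C)=O)[C@@](C)(CCO[Si](C)(C)C(C)(C)C)C=CC1=O | intermediate
18 | (6R,7R)-6-{2-[(tert-butyldimethylsilyl)oxy]ethyl}-2,2,6-trimethyl-7-(3-oxobutyl)oxepan-3-one | CC1(C)O[C@H](CCC(C)=O)[C@@](C)(CCO[Si](C)(C)C(C)(C)C)CCC1=O | intermediate
19 | (6R,7R)-6-(2-hydroxyethyl)-2,2,6-trimethyl-7-(3-oxobutyl)oxepan-3-one | CC1(C)O[C@H](CCC(C)=O)[C@@](C)(CCO)CCC1=O | intermediate
20 | 2-[(2R,3R)-3,7,7-trimethyl-6-oxo-2-(3-oxobutyl)oxepan-3-yl]acetaldehyde | CC1(C)O[C@H](CCC(C)=O)[C@@](C)(CC=O)CCC1=O | intermediate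
21 | (5aR,6R,7S,9aR)-7-hydroxy-2,2,5a,7-tetramethyl-3-oxodecahydro-1-benzoxepine-6-carbaldehyde | CC1(C)O[C@@H]2CC[C@](C)(O)[C@H](C=O)[C@@]2(C)CCC1=O | intermediate
22 | (5aR,6R,7S,9aR)-2,2,5a,7-tetramethyl-3-oxo-7-[(trimethylsilyl)oxy]decahydro-1-benzoxepine-6-carbaldehyde | CC1(C)O[C@@H]2CC[C@](C)(O[Si](C)(C)C)[C@H](C=O)[C@@]2(C)CCC1=O | intermediate
23 | 2,4,4-trimethylcyclohex-2-en-1-one | CC1=CC(C)(C)CCC1=O | starting material
24 | 2,4,4-trimethylcyclohexa-2,5-dien-1-one | CC1=CC(C)(C)C=CC1=O | intermediate
25 | alkylzinc enolate of the (R)-conjugate adduct (not isolated) | CC1=CC(C)(C)[C@H](CCC2(C)OCCO2)C=C1O[Zn]CCC1(C)OCCO1 | intermediate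
26 | trimethyl({(6R)-3,5,5-trimethyl-6-[2-(2-methyl-1,3-dioxolan-2-yl)ethyl]cyclohexa-1,3-dien-2-yl}oxy)silane | CC1=CC(C)(C)[C@H](CCC2(C)OCCO2)C=C1O[Si](C)(C)C | intermediate
27 | trimethyl({(5R)-2,4,4-trimethyl-5-[2-(2-methyl-1,3-dioxolan-2-yl)ethyl]bicyclo[4.1.0]hept-2-en-1-yl}oxy)silane | CC1=CC(C)(C)[C@H](CCC3(C)OCCO3)C2CC12O[Si](C)(C)C | intermediate
28 | (5S)-6-chloro-2,4,4-trimethyl-5-[2-(2-methyl-1,3-dioxolan-2-yl)ethyl]cyclohept-2-en-1-one (not isolated) | CC1=CC(C)(C)[C@H](CCC2(C)OCCO2)C(Cl)CC1=O | intermediate
29 | (5R)-2,4,4-trimethyl-5-[2-(2-methyl-1,3-dioxolan-2-yl)ethyl]cyclohepta-2,6-dien-1-one | CC1=CC(C)(C)[C@H](CCC2(C)OCCO2)C=CC1=O | intermediate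
30 | (5R)-2,4,4-trimethyl-5-(3-oxobutyl)cyclohepta-2,6-dien-1-one | CC1=CC(C)(C)[C@H](CCC(C)=O)C=CC1=O | intermediate
31 | (1R,3aR,8aR)-1-hydroxy-1,4,4,6-tetramethyl-2,3,3a,4,8,8a-hexahydroazulen-7(1H)-one, cis-fused | CC1=CC(C)(C)[C@@H]2CC[C@@](C)(O)[C@@H]2CC1=O | intermediate
32 | (1R,3aR,7S,8aR)-1,4,4,6-tetramethyl-1,2,3,3a,4,7,8,8a-octahydroazulene-1,7-diol | CC1=CC(C)(C)[C@@H]2CC[C@@](C)(O)[C@@H]2C[C@@H]1O | intermediate
33 | (1R,3aR,7S,8aR)-1,4,4,6-tetramethyl-7-[(tributylstannyl)methoxy]-1,2,3,3a,4,7,8,8a-octahydroazulen-1-ol | CC1=CC(C)(C)[C@@H]2CC[C@@](C)(O)[C@@H]2C[C@@H]1OC[Sn](CCCC)(CCCC)CCCC | intermediate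
34 | (1R,3aR,5S,8aR)-5-(hydroxymethyl)-1,4,4,6-tetramethyl-1,2,3,3a,4,5,8,8a-octahydroazulen-1-ol | OC[C@@H]1C(C)(C)[C@@H]2CC[C@@](C)(O)[C@@H]2CC=C1C | intermediate
35 | epoxy diol: 6,7-epoxide of 34, oxygen cis to CH2OH and to the ring-D bonds | OC[C@@H]1C(C)(C)[C@@H]2CC[C@@](C)(O)[C@@H]2C[C@@H]2O[C@@]21C | intermediate
36 | 1-phenyl-1H-tetrazol-5-yl sulfide of 35 | c1ccc(cc1)-n1nnnc1SC[C@@H]1C(C)(C)[C@@H]2CC[C@@](C)(O)[C@@H]2C[C@@H]2O[C@@]21C | intermediate
37 | 1-phenyl-1H-tetrazol-5-yl sulfone of 35 | c1ccc(cc1)-n1nnnc1S(=O)(=O)C[C@@H]1C(C)(C)[C@@H]2CC[C@@](C)(O)[C@@H]2C[C@@H]2O[C@@]21C | intermediate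
38 | (E)-alkene from 22 and 37, 7-O-trimethylsilyl | CC1(C)O[C@@H]2CC[C@](C)(O[Si](C)(C)C)[C@H](/C=C/[C@@H]3C(C)(C)[C@@H]4CC[C@@](C)(O)[C@@H]4C[C@@H]4O[C@@]43C)[C@@]2(C)CCC1=O | intermediate
39 | 7-O-trimethylsilyl ether of the target | CC1(C)O[C@@H]2CC[C@](C)(O[Si](C)(C)C)[C@H](CC[C@@H]3C(C)(C)[C@@H]4CC[C@@](C)(O)[C@@H]4C[C@@H]4O[C@@]43C)[C@@]2(C)CCC1=O | intermediate
40 | CNP0259752.1 | CC1(C)O[C@@H]2CC[C@](C)(O)[C@H](CC[C@@H]3C(C)(C)[C@@H]4CC[C@@](C)(O)[C@@H]4C[C@@H]4O[C@@]43C)[C@@]2(C)CCC1=O | target

## Step count and least certain steps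

Total: 33 steps. Longest linear sequence: 21 steps (steps 1–18 and 31–33). The right half takes 12 steps (steps 19–30).

**Step 9 (key step, proposed new method).** The silyl ketene acetal may fail to reach the bicyclic boat. The chain on the fully substituted alkene terminus must eclipse the ring oxygen across the forming bond. On heating, loss of the silyl group or fragmentation of the lactone could then outrun the shift, and twist geometries could erode the diastereoselectivity.

Fallback (known chemistry): the two centres are set by an open-chain glycolate Ireland–Claisen rearrangement and the ring is closed afterwards. It sets out from ketone 4 and returns at acid 13.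
- CBS reduction of 4 with the (R)-catalyst would give (S,Z)-6-[(tert-butyldimethylsilyl)oxy]-4-methylhex-3-en-2-ol F1.
- Esterification (dicyclohexylcarbodiimide, DMAP) with [(2-methylpent-4-en-2-yl)oxy]acetic acid F2, itself made from 2-methylpent-4-en-2-ol, NaH and bromoacetic acid, would give the allyl glycolate ester F3.
- Rearrangement through the chelated enolate (LiN(SiMe3)2, Me3SiCl) passes a chair. The enolate geometry and the transition-state shape are both inverted relative to step 9, so the (S)-carbinol and the (Z)-alkene should give the same (S,S) pair in the open-chain acid F4.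
- Ring-closing metathesis with the second-generation Grubbs catalyst between the allyl ether and the propenyl group closes the oxepene and returns 13.

**Step 11.** The ene step of the selenium dioxide oxidation has to take place at a cis-disubstituted alkene whose far carbon is neopentyl, so conversion may stall before hydroxylation.

Fallback: a radical allylic oxidation. It sets out from acid 13 and returns at diol 15.
- Me3SiCHN2 gives the methyl ester F5.
- Rh2(cap)4 (cap = caprolactamate) with t-BuOOH gives the enone ester F6 by hydrogen abstraction and peroxide trapping.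
- iBu2AlH reduces ester and enone together to 15.
- The price is possible trapping at the other allyl terminus, which would have to be separated.

**Step 17.** The amine may also condense with the methyl ketone, whose enamine would add to the aldehyde and give the isomeric six-membered ring. The desired aldol may lose water to the tetrasubstituted enal.

Fallback: a Reformatsky-type closure that fixes the nucleophilic carbon beforehand. It sets out from aldehyde 20 and returns at aldol 21.
- Selective organocatalytic α-bromination of the aldehyde (N-bromosuccinimide, pyrrolidine catalyst) gives the α-bromo aldehyde F7.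
- SmI2 at −78 °C gives the samarium enolate at that carbon only, which closes onto the methyl ketone through a chelate.

**Step 24.** Electron transfer to the cross-conjugated dienone may outrun ketyl formation, leading to plain reduction or dimerisation of the dienone. Chelation in such a pathway could also erode the preference for hydroxyl trans to the ring CH2.

Fallback: a hydrogen-atom-transfer radical conjugate addition. It sets out from keto dienone 30 and returns at hydroxy enone 31.
- Kinetic silylation of the methyl ketone (KN(SiMe3)2, t-BuMe2SiCl, −78 °C) gives the silyl enol ether F8.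
- Fe(acac)3 and PhSiH3 in ethanol generate the α-silyloxy radical, which closes 5-exo onto the enone to the cis-fused silyl ether F9.
- Bu4NF gives 31.
- The carbinol configuration would then rest on steric control only.

**Step 31.** The sulfonyl carbanion may deprotonate the hindered aldehyde instead of adding to it, followed by β-elimination of silanolate, and addition is slow between two branched partners.

Fallback: a non-basic organocerium addition followed by deoxygenation. It sets out from epoxy diol 35 and returns at silyl ether 39.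
- I2, PPh3 and imidazole give the primary iodide F10.
- t-BuLi and then CeCl3 give the organocerium reagent, which adds to aldehyde 22 to give the secondary alcohol F11 as a mixture of carbinol epimers.
- PhOC(S)Cl and DMAP give the thionocarbonate F12.
- Barton–McCombie reduction (Bu3SnH, AIBN) gives 39.

## Further compounds

F1 | step 9 | (S,Z)-6-[(tert-butyldimethylsilyl)oxy]-4-methylhex-3-en-2-ol | C[C@H](O)/C=C(/C)CCO[Si](C)(C)C(C)(C)C
F2 | step 9 | [(2-methylpent-4-en-2-yl)oxy]acetic acid | C=CCC(C)(C)OCC(=O)O
F3 | step 9 | (S,Z)-6-[(tert-butyldimethylsilyl)oxy]-4-methylhex-3-en-2-yl [(2-methylpent-4-en-2-yl)oxy]acetate | C=CCC(C)(C)OCC(=O)O[C@@H](C)/C=C(/C)CCO[Si](C)(C)C(C)(C)C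
F4 | step 9 | (2S,3S,E)-3-{2-[(tert-butyldimethylsilyl)oxy]ethyl}-3-methyl-2-[(2-methylpent-4-en-2-yl)oxy]hex-4-enoic acid | C=CCC(C)(C)O[C@H](C(=O)O)[C@@](C)(CCO[Si](C)(C)C(C)(C)C)/C=C/C
F5 | step 11 | methyl ester of 13 | CC1(C)O[C@H](C(=O)OC)[C@@](C)(CCO[Si](C)(C)C(C)(C)C)C=CC1
F6 | step 11 | methyl (2S,3S)-3-{2-[(tert-butyldimethylsilyl)oxy]ethyl}-3,7,7-trimethyl-6-oxo-2,3,6,7-tetrahydrooxepine-2-carboxylate | CC1(C)O[C@H](C(=O)OC)[C@@](C)(CCO[Si](C)(C)C(C)(C)C)C=CC1=O
F7 | step 17 | 2-bromo-2-[(2R,3S)-3,7,7-trimethyl-6-oxo-2-(3-oxobutyl)oxepan-3-yl]acetaldehyde, both epimers | CC1(C)O[C@H](CCC(C)=O)[C@@](C)(C(Br)C=O)CCC1=O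
F8 | step 24 | (5R)-5-{3-[(tert-butyldimethylsilyl)oxy]but-3-en-1-yl}-2,4,4-trimethylcyclohepta-2,6-dien-1-one | CC1=CC(C)(C)[C@H](CCC(=C)O[Si](C)(C)C(C)(C)C)C=CC1=O
F9 | step 24 | tert-butyldimethylsilyl ether of 31 | CC1=CC(C)(C)[C@@H]2CC[C@@](C)(O[Si](C)(C)C(C)(C)C)[C@@H]2CC1=O
F10 | step 31 | primary iodide from 35 | IC[C@@H]1C(C)(C)[C@@H]2CC[C@@](C)(O)[C@@H]2C[C@@H]2O[C@@]21C
F11 | step 31 | secondary alcohol from 22 and the organocerium reagent, both carbinol epimers | CC1(C)O[C@@H]2CC[C@](C)(O[Si](C)(C)C)[C@H](C(O)C[C@@H]3C(C)(C)[C@@H]4CC[C@@](C)(O)[C@@H]4C[C@@H]4O[C@@]43C)[C@@]2(C)CCC1=O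
F12 | step 31 | O-phenyl thionocarbonate of F11 | CC1(C)O[C@@H]2CC[C@](C)(O[Si](C)(C)C)[C@H](C(OC(=S)Oc3ccccc3)C[C@@H]3C(C)(C)[C@@H]4CC[C@@](C)(O)[C@@H]4C[C@@H]4O[C@@]43C)[C@@]2(C)CCC1=O
A1 | alternative 1 | methyl diepoxy β-keto ester, open-chain precursor | COC(=O)CC(=O)CC[C@H]1O[C@]1(C)CC[C@H]1OC1(C)C
A2 | alternative 1 | rings A/B hydroxy β-keto ester | CC1(C)O[C@@H]2CCC(=O)[C@H](C(=O)OC)[C@@]2(C)CC[C@H]1O
A3 | alternative 2 | tertiary hydroxy diketone with silyloxy group | CC(C)(O)C(=O)CC[C@]1(C)[C@H](O[Si](C)(C)C(C)(C)C)CCCC1=O
A4 | alternative 2 | trans-fused oxepanone–cyclohexane silyl ether | CC1(C)O[C@@H]2CCC[C@@H](O[Si](C)(C)C(C)(C)C)[C@@]2(C)CCC1=O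
A5 | alternative 3 | 2-methylcyclopent-2-en-1-one | CC1=CCCC1=O
A6 | alternative 3 | 2-hydroxy-2-methyl-3-vinylcyclopentan-1-one | C=C[C@@H]1CCC(=O)[C@@]1(C)O
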